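**Strategy.** Everything rests on cutting the bond between aromatic carbon C3a and the carbinol carbon C3 of the dihydrofuran ring. The key step exploits that C3a lies ortho to ring oxygen O1, so an iodine on that carbon and an aldehyde carbon C3 are the two ends of the five-atom chain C3a–C7a–O1–C2–C3. An intramolecular Nozaki–Hiyama–Kishi reaction of this open-chain (R)-α-aryloxy aldehyde closes the five-membered ring and sets the C3 carbinol trans to the C2 isopropenyl group in one operation. C2 is set beforehand by palladium-catalysed asymmetric opening of racemic isopropenyloxirane with the iodophenol. The Z enoate is finally built on the C3 hydroxyl by acylation and Still–Gennari olefination.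

Key step: step 6

Remark: atoms are numbered as in 2,3-dihydro-1-benzofuran (O1, C2, C3, C3a, C4 to C7, C7a), also in the open-chain precursors; the target is (2R,3S), trans, with a Z enoate.

Step 1
Reactants: 1 2,4-dihydroxyacetophenone
Product: 2 1-(2,4-dihydroxy-5-iodophenyl)ethan-1-one
Conditions: ICl (1.05 equiv), AcOH, rt
Reagents that add atoms: iodine monochloride, ClI
Why: Electrophilic aromatic iodination should go to C5, which is para to the chelated 2-hydroxyl, ortho to the free 4-hydroxyl and less hindered than C3 between the two oxygens; no stereocentre is formed.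

Step 2
Reactants: 3 methacrolein (2-methylprop-2-enal)
Product: 4 rac-2-(prop-1-en-2-yl)oxirane
Conditions: Me3S+ I−, n-BuLi, THF, −10 °C; then 3, −10 °C → rt
Reagents that add atoms: trimethylsulfonium iodide, C[S+](C)C.[I-]
Why: Corey–Chaykovsky epoxidation, in which the unstabilised sulfonium ylide adds 1,2 to the enal carbonyl and closes to the vinyl oxirane; the racemate is wanted because step 3 is stereoconvergent.

Step 3
Reactants: 2 1-(2,4-dihydroxy-5-iodophenyl)ethan-1-one; 4 rac-2-(prop-1-en-2-yl)oxirane (1.3 equiv)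
Product: 5 1-(2-hydroxy-4-{[(2R)-1-hydroxy-3-methylbut-3-en-2-yl]oxy}-5-iodophenyl)ethan-1-one
Conditions: Pd2(dba)3·CHCl3 (1 mol %), (S,S)-DACH-phenyl Trost ligand (3 mol %), CH2Cl2, rt
Reagents that add atoms: none
Why: Trost palladium-catalysed dynamic kinetic asymmetric allylic etherification of a vinyl epoxide: the two π-allylpalladium diastereomers interconvert through the unsubstituted CH2 terminus, the free 4-hydroxyl (more acidic than the chelated 2-hydroxyl) is delivered to the branched terminus by hydrogen bonding to the alkoxide, and the ligand should set the new C–O stereocentre as R (the (S,S) hand is assigned by analogy with additions to butadiene monoepoxide, and the antipodal ligand is used if the sense proves opposite); ionisation of the vinyl epoxide at rt should outrun insertion into the C–I bond.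

Step 4
Reactants: 5 1-(2-hydroxy-4-{[(2R)-1-hydroxy-3-methylbut-3-en-2-yl]oxy}-5-iodophenyl)ethan-1-one
Product: 7 1-(2-[(tert-butyldimethylsilyl)oxy]-4-{[(2R)-1-hydroxy-3-methylbut-3-en-2-yl]oxy}-5-iodophenyl)ethan-1-one, via sodium phenoxide 6 (not isolated)
Conditions: NaH (1.0 equiv), THF/DMF, 0 °C; then TBSCl (1.05 equiv), 0 °C → rt
Reagents that add atoms: tert-butyldimethylsilyl chloride, CC(C)(C)[Si](C)(C)Cl
Why: Chemoselective O-silylation of a phenoxide, since one equivalent of NaH removes only the phenolic proton and the neutral primary alcohol is left free; no stereocentre is touched.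

Step 5
Reactants: 7 1-(2-[(tert-butyldimethylsilyl)oxy]-4-{[(2R)-1-hydroxy-3-methylbut-3-en-2-yl]oxy}-5-iodophenyl)ethan-1-one
Product: 8 (2R)-2-{4-acetyl-5-[(tert-butyldimethylsilyl)oxy]-2-iodophenoxy}-3-methylbut-3-enal
Conditions: Dess–Martin periodinane (1.2 equiv), CH2Cl2, 0 °C; filtered cold and used at once
Reagents that add atoms: none
Why: Dess–Martin oxidation of the primary alcohol under non-basic conditions, chosen so that the α-aryloxy, β,γ-unsaturated aldehyde should neither epimerise nor move into conjugation.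

Step 6
Reactants: 8 (2R)-2-{4-acetyl-5-[(tert-butyldimethylsilyl)oxy]-2-iodophenoxy}-3-methylbut-3-enal
Product: 11 1-[(2R,3S)-6-[(tert-butyldimethylsilyl)oxy]-3-hydroxy-2-(prop-1-en-2-yl)-2,3-dihydro-1-benzofuran-5-yl]ethan-1-one, via arylchromium dichloride 9 (not isolated), via chromium alkoxide 10 (not isolated)
Conditions: CrCl2 (4 equiv), NiCl2 (1 mol %), degassed DMF, rt; then pH 7 aqueous buffer
Reagents that add atoms: none
Why: Zerovalent nickel, formed from NiCl2 by divalent chromium, inserts into the C–I bond and hands the aryl group to trivalent chromium, and the arylchromium dichloride 9 then adds to the aldehyde carbon through a chromium-bound four-centre transition state (intramolecular Nozaki–Hiyama–Kishi reaction, the closest known type being aryl iodide–aldehyde cyclisations to benzo-fused carbinols). The dihydrofuran ring is closed in a 5-exo-trig mode, C3a attacking the carbonyl carbon C3. The new C3 stereocentre is controlled by the existing C2 centre: in the envelope transition state the bulky chromium-bound oxygen should turn away from the isopropenyl group, leaving the aldehyde hydrogen next to it, so the trans (2R,3S) carbinol is expected. The step needs chemoselectivity for the aldehyde over the aryl ketone and the isopropenyl double bond; organochromium reagents add to aldehydes but not to ketones or unactivated alkenes, and nickel is kept at 1 mol % so that aryl transfer to chromium should outrun 5-exo carbonickelation of the alkene. Regiochemistry is fixed by the iodine on the carbon ortho to O1, and the non-basic medium should keep the α-aryloxy aldehyde from epimerising before it is consumed.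

Step 7
Reactants: 12 ethyl 2-[bis(2,2,2-trifluoroethoxy)phosphoryl]propanoate (racemic)
Product: 14 2-[bis(2,2,2-trifluoroethoxy)phosphoryl]propanoic acid, via lithium carboxylate 13 (not isolated)
Conditions: LiOH·H2O (1.0 equiv), THF/H2O, 0 °C; then 1 M HCl to pH 2
Reagents that add atoms: lithium hydroxide, [Li+].[OH-]
Why: Saponification of the carboxylic ester with one equivalent of hydroxide at 0 °C, where attack at the carboxyl carbon should be faster than at phosphorus; the α-carbon is racemic, which is irrelevant.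

Step 8
Reactants: 11 1-[(2R,3S)-6-[(tert-butyldimethylsilyl)oxy]-3-hydroxy-2-(prop-1-en-2-yl)-2,3-dihydro-1-benzofuran-5-yl]ethan-1-one; 14 2-[bis(2,2,2-trifluoroethoxy)phosphoryl]propanoic acid
Product: 15 (2R,3S)-5-acetyl-6-[(tert-butyldimethylsilyl)oxy]-2-(prop-1-en-2-yl)-2,3-dihydro-1-benzofuran-3-yl 2-[bis(2,2,2-trifluoroethoxy)phosphoryl]propanoate
Conditions: DCC (1.5 equiv), DMAP (0.1 equiv), CH2Cl2, 0 °C → rt
Reagents that add atoms: none
Why: Steglich esterification, in which the C3–O bond is not broken, so the trans (2R,3S) configuration is retained; the product is a mixture of epimers at the phosphonate carbon, which becomes an alkene carbon in step 10.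

Step 9
Reactants: 16 (2Z)-but-2-ene-1,4-diyl diacetate
Product: 18 2-oxoethyl acetate (acetoxyacetaldehyde), via ozonide 17 (not isolated)
Conditions: O3, CH2Cl2, −78 °C; then Me2S, −78 °C → rt
Reagents that add atoms: ozone, [O-][O+]=O
Why: Ozonolysis with reductive work-up cleaves the symmetric alkene into two molecules of the aldehyde, which is used fresh because it oligomerises on standing.

Step 10
Reactants: 15 (2R,3S)-5-acetyl-6-[(tert-butyldimethylsilyl)oxy]-2-(prop-1-en-2-yl)-2,3-dihydro-1-benzofuran-3-yl 2-[bis(2,2,2-trifluoroethoxy)phosphoryl]propanoate; 18 2-oxoethyl acetate (1.5 equiv)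
Product: 20 (2R,3S)-5-acetyl-6-[(tert-butyldimethylsilyl)oxy]-2-(prop-1-en-2-yl)-2,3-dihydro-1-benzofuran-3-yl (2Z)-4-(acetyloxy)-2-methylbut-2-enoate, via potassium phosphonate carbanion 19 (not isolated)
Conditions: KN(SiMe3)2 (1.0 equiv), 18-crown-6 (3 equiv), THF, −78 °C; then 18, −78 °C
Reagents that add atoms: none
Why: Still–Gennari variant of the Horner–Wadsworth–Emmons reaction: the bis(trifluoroethyl) phosphonate CH is far more acidic than the aryl methyl ketone, so one equivalent of base forms only that anion, and its adduct with the aldehyde should eliminate fast under dissociating conditions to give the kinetic Z trisubstituted enoate (ester cis to CH2OAc).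

Step 11
Reactants: 20 (2R,3S)-5-acetyl-6-[(tert-butyldimethylsilyl)oxy]-2-(prop-1-en-2-yl)-2,3-dihydro-1-benzofuran-3-yl (2Z)-4-(acetyloxy)-2-methylbut-2-enoate
Product: 21 (2R,3S)-5-acetyl-6-hydroxy-2-(prop-1-en-2-yl)-2,3-dihydro-1-benzofuran-3-yl (2Z)-4-(acetyloxy)-2-methylbut-2-enoate
Conditions: Bu4NF (1.1 equiv), AcOH (1.2 equiv), THF, 0 °C
Reagents that add atoms: none
Why: Fluoride cleavage of the aryl silyl ether, buffered with acetic acid so that the allylic acetate, the Z enoate and the benzylic ester (which would ionise toward the benzofuran under acid) should survive; no stereocentre is affected.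

**Compound list**

1 | 2,4-dihydroxyacetophenone | CC(=O)c1ccc(O)cc1O | starting material
2 | 1-(2,4-dihydroxy-5-iodophenyl)ethan-1-one | CC(=O)c1cc(I)c(O)cc1O | intermediate
3 | methacrolein (2-methylprop-2-enal) | C=C(C)C=O | starting material
4 | rac-2-(prop-1-en-2-yl)oxirane | C=C(C)C1CO1 | intermediate
5 | 1-(2-hydroxy-4-{[(2R)-1-hydroxy-3-methylbut-3-en-2-yl]oxy}-5-iodophenyl)ethan-1-one | C=C(C)[C@H](CO)Oc1cc(O)c(C(C)=O)cc1I | intermediate
6 | sodium 2-acetyl-5-{[(2R)-1-hydroxy-3-methylbut-3-en-2-yl]oxy}-4-iodophenolate (not isolated) | C=C(C)[C@H](CO)Oc1cc([O-])c(C(C)=O)cc1I.[Na+] | intermediate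
7 | 1-(2-[(tert-butyldimethylsilyl)oxy]-4-{[(2R)-1-hydroxy-3-methylbut-3-en-2-yl]oxy}-5-iodophenyl)ethan-1-one | C=C(C)[C@H](CO)Oc1cc(O[Si](C)(C)C(C)(C)C)c(C(C)=O)cc1I | intermediate
8 | (2R)-2-{4-acetyl-5-[(tert-butyldimethylsilyl)oxy]-2-iodophenoxy}-3-methylbut-3-enal | C=C(C)[C@H](C=O)Oc1cc(O[Si](C)(C)C(C)(C)C)c(C(C)=O)cc1I | intermediate
9 | arylchromium dichloride from 8, trivalent chromium on the carbon that carried iodine (not isolated) | C=C(C)[C@H](C=O)Oc1cc(O[Si](C)(C)C(C)(C)C)c(C(C)=O)cc1[Cr](Cl)Cl | intermediate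
10 | chromium dichloride alkoxide of 11, trivalent chromium on the C3 oxygen (not isolated) | C=C(C)[C@H]1Oc2cc(O[Si](C)(C)C(C)(C)C)c(C(C)=O)cc2[C@@H]1O[Cr](Cl)Cl | intermediate
11 | 1-[(2R,3S)-6-[(tert-butyldimethylsilyl)oxy]-3-hydroxy-2-(prop-1-en-2-yl)-2,3-dihydro-1-benzofuran-5-yl]ethan-1-one (trans) | C=C(C)[C@H]1Oc2cc(O[Si](C)(C)C(C)(C)C)c(C(C)=O)cc2[C@@H]1O | intermediate
12 | ethyl 2-[bis(2,2,2-trifluoroethoxy)phosphoryl]propanoate (racemic) | CCOC(=O)C(C)P(=O)(OCC(F)(F)F)OCC(F)(F)F | starting material
13 | lithium 2-[bis(2,2,2-trifluoroethoxy)phosphoryl]propanoate (not isolated) | [Li+].[O-]C(=O)C(C)P(=O)(OCC(F)(F)F)OCC(F)(F)F | intermediate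
14 | 2-[bis(2,2,2-trifluoroethoxy)phosphoryl]propanoic acid (racemic) | OC(=O)C(C)P(=O)(OCC(F)(F)F)OCC(F)(F)F | intermediate
15 | (2R,3S)-5-acetyl-6-[(tert-butyldimethylsilyl)oxy]-2-(prop-1-en-2-yl)-2,3-dihydro-1-benzofuran-3-yl 2-[bis(2,2,2-trifluoroethoxy)phosphoryl]propanoate (both epimers at the phosphonate carbon) | C=C(C)[C@H]1Oc2cc(O[Si](C)(C)C(C)(C)C)c(C(C)=O)cc2[C@@H]1OC(=O)C(C)P(=O)(OCC(F)(F)F)OCC(F)(F)F | intermediate
16 | (2Z)-but-2-ene-1,4-diyl diacetate | CC(=O)OC/C=C\COC(C)=O | starting material
17 | (1,2,4-trioxolane-3,5-diyl)bis(methylene) diacetate, the ozonide of 16 (not isolated) | CC(=O)OCC1OOC(COC(C)=O)O1 | intermediate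
18 | 2-oxoethyl acetate (acetoxyacetaldehyde) | CC(=O)OCC=O | intermediate
19 | potassium salt of the phosphonate carbanion of 15 (not isolated) | C=C(C)[C@H]1Oc2cc(O[Si](C)(C)C(C)(C)C)c(C(C)=O)cc2[C@@H]1OC(=O)[C-](C)P(=O)(OCC(F)(F)F)OCC(F)(F)F.[K+] | intermediate
20 | (2R,3S)-5-acetyl-6-[(tert-butyldimethylsilyl)oxy]-2-(prop-1-en-2-yl)-2,3-dihydro-1-benzofuran-3-yl (2Z)-4-(acetyloxy)-2-methylbut-2-enoate | C=C(C)[C@H]1Oc2cc(O[Si](C)(C)C(C)(C)C)c(C(C)=O)cc2[C@@H]1OC(=O)/C(C)=C\COC(C)=O | intermediate
21 | (2R,3S)-5-acetyl-6-hydroxy-2-(prop-1-en-2-yl)-2,3-dihydro-1-benzofuran-3-yl (2Z)-4-(acetyloxy)-2-methylbut-2-enoate | C=C(C)[C@H]1Oc2cc(O)c(C(C)=O)cc2[C@@H]1OC(=O)/C(C)=C\COC(C)=O | target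

**Total step count:** 11.
**Longest linear sequence:** 8 steps (steps 1, 3, 4, 5, 6, 8, 10 and 11).

**Steps most likely to fail**

1. Step 6. The addition of the arylchromium to the aldehyde may show poor facial selectivity, so that the cis carbinol forms beside or instead of the trans one. The fallback sets out from 8 and comes back at 15. The closure is run as in step 6 and the C3 epimer, 1-[(2R,3R)-6-[(tert-butyldimethylsilyl)oxy]-3-hydroxy-2-(prop-1-en-2-yl)-2,3-dihydro-1-benzofuran-5-yl]ethan-1-one F1, is separated. F1 is esterified with acid 14 under Mitsunobu conditions (PPh3, diisopropyl azodicarboxylate, toluene, 0 °C). The carboxylate should enter with inversion at C3, and any ionised benzylic intermediate would also be captured anti to the isopropenyl group, so F1 is funnelled into 15 while trans material continues through step 8.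

2. Step 3. The phenoxide may attack the unsubstituted allyl terminus (linear ether), enantiofacial discrimination may be low, or zerovalent palladium may be consumed by insertion into the C–I bond. The fallback sets out from 4 and 2 and comes back at 5. Hydrolytic kinetic resolution of 4 (H2O 0.45 equiv, (R,R)-N,N'-bis(3,5-di-tert-butylsalicylidene)cyclohexane-1,2-diaminocobalt acetate with trivalent cobalt, 0.5 mol %, 0 °C → rt; the hand chosen by analogy with simple terminal epoxides) should give (2S)-3-methylbut-3-ene-1,2-diol F2. Silylation of the primary hydroxyl (TBSCl, imidazole, CH2Cl2, 0 °C) gives (2S)-1-[(tert-butyldimethylsilyl)oxy]-3-methylbut-3-en-2-ol F3. Mitsunobu etherification of 2 with F3 (PPh3, diisopropyl azodicarboxylate, toluene, 0 °C) should engage the more acidic 4-hydroxyl with inversion and give 1-(4-{[(2R)-1-[(tert-butyldimethylsilyl)oxy]-3-methylbut-3-en-2-yl]oxy}-2-hydroxy-5-iodophenyl)ethan-1-one F4. Camphorsulfonic acid in MeOH at 0 °C then frees the primary alcohol to give 5.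

3. Step 10. Z selectivity may erode on the fully functionalised substrate, where the E enoate is hard to remove, and the phosphonate anion may enolise aldehyde 18 instead of adding to it. The fallback sets out from 14 and 18, uses 11, and comes back at 20. Acid 14 is converted into tert-butyl 2-[bis(2,2,2-trifluoroethoxy)phosphoryl]propanoate F5 (tert-butyl 2,2,2-trichloroacetimidate, cat. BF3·OEt2, CH2Cl2/cyclohexane, rt). Still–Gennari olefination of F5 with 18 (KN(SiMe3)2, 18-crown-6, THF, −78 °C) gives tert-butyl (2Z)-4-(acetyloxy)-2-methylbut-2-enoate F6, from which any E isomer is removed by chromatography at this small-molecule stage. Trifluoroacetic acid in CH2Cl2 at 0 °C gives (2Z)-4-(acetyloxy)-2-methylbut-2-enoic acid F7. Yamaguchi esterification of 11 with F7 (2,4,6-trichlorobenzoyl chloride, Et3N, THF; then 11, DMAP, toluene, rt) gives 20.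

**Further compounds**

F1 | step 6 | 1-[(2R,3R)-6-[(tert-butyldimethylsilyl)oxy]-3-hydroxy-2-(prop-1-en-2-yl)-2,3-dihydro-1-benzofuran-5-yl]ethan-1-one | C=C(C)[C@H]1Oc2cc(O[Si](C)(C)C(C)(C)C)c(C(C)=O)cc2[C@H]1O
F2 | step 3 | (2S)-3-methylbut-3-ene-1,2-diol | C=C(C)[C@@H](CO)O
F3 | step 3 | (2S)-1-[(tert-butyldimethylsilyl)oxy]-3-methylbut-3-en-2-ol | C=C(C)[C@@H](CO[Si](C)(C)C(C)(C)C)O
F4 | step 3 | 1-(4-{[(2R)-1-[(tert-butyldimethylsilyl)oxy]-3-methylbut-3-en-2-yl]oxy}-2-hydroxy-5-iodophenyl)ethan-1-one | C=C(C)[C@H](CO[Si](C)(C)C(C)(C)C)Oc1cc(O)c(C(C)=O)cc1I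
F5 | step 10 | tert-butyl 2-[bis(2,2,2-trifluoroethoxy)phosphoryl]propanoate | CC(C)(C)OC(=O)C(C)P(=O)(OCC(F)(F)F)OCC(F)(F)F
F6 | step 10 | tert-butyl (2Z)-4-(acetyloxy)-2-methylbut-2-enoate | CC(C)(C)OC(=O)/C(C)=C\COC(C)=O
F7 | step 10 | (2Z)-4-(acetyloxy)-2-methylbut-2-enoic acid | OC(=O)/C(C)=C\COC(C)=O
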